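## Retrosynthetic overview

1. The target is a cis-(2S,4R) 4-hydroxy-dihydropyran (ring B: O1, C2, C3, C4, C4a, C8a) fused through the C4a=C8a enol-ether bond to a cyclohexenone (ring A: C4a, C5 to C8, C8a, ketone at C5). The C4 carbinol is taken back one oxidation level to a ketone, giving the 4,5-dione.
2. Enabling feature: in ring B the oxygen on C4 and O1 on C2 are 1,3-related and O1 ends on the sp2 carbon C8a. C2–O1 is therefore a latent aldehyde C=O, and C3–C4(O)–C4a=C8a(O) is a latent 1,3-dioxygenated diene that already exists, in enolised form, in 2-acetylcyclohexane-1,3-dione.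
3. Key disconnection: C2–C3 and O1–C8a together, by a catalytic asymmetric aldol/cyclocondensation (formal oxa-Diels–Alder reaction) of octadecanal with a 1-methoxy-3-silyloxy diene built into ring A.
4. Ring order: ring A is bought; ring B is closed in the key step, which also sets C2; C4 is set last by substrate-controlled 1,2-reduction.

Key step: step 3

Remarks on the chemistry:
- Chromenone numbering (O1, C2, C3, C4, C4a, C5 to C8, C8a) is used for all intermediates.
- Assumption: (R)-BINOL is taken as the ligand antipode that exposes the Re face of the aldehyde (O > alkyl > H), by analogy with BINOL–Ti(OiPr)4 allylations and aldol additions. If the sense is the opposite, (S)-BINOL is used and nothing else changes.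

## Route

Step 1
Reactants: 1 2-acetylcyclohexane-1,3-dione
Product: 2 2-acetyl-3-methoxycyclohex-2-en-1-one
Conditions: Me3SiCHN2 (2 M in hexanes, 1.2 equiv), MeOH/toluene (1:4), 0 °C to rt
Reagents that add atoms: (trimethylsilyl)diazomethane, C[Si](C)(C)C=[N+]=[N-]
Why: Diazoalkane O-methylation of a vinylogous carboxylic acid: the acidic enol of 1 protonates the diazo reagent and the triketonate should be methylated at a ring oxygen (two of its three oxygens are ring oxygens, and the endocyclic enol ether avoids the allylic strain of the exocyclic isomer), which fixes C8a as the carbon that carries the leaving group; no stereocenter is formed.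

Step 2
Reactants: 2 2-acetyl-3-methoxycyclohex-2-en-1-one
Product: 4 3-methoxy-2-[1-(trimethylsilyloxy)ethenyl]cyclohex-2-en-1-one, via lithium enolate 3 (not isolated)
Conditions: LiN(iPr)2 (1.1 equiv), THF, −78 °C; Me3SiCl (1.5 equiv), −78 to 0 °C; pentane, filtration under argon, no aqueous work-up
Reagents that add atoms: chlorotrimethylsilane, C[Si](C)(C)Cl
Why: Kinetic enolate formation and O-silylation: the acetyl CH3 is the most acidic and least hindered C–H (the ring CH2 groups are α′ or γ to a less acidifying vinylogous-ester carbonyl), so the amide base at −78 °C followed by Me3SiCl should give the cross-conjugated silyloxy diene whose =CH2 terminus is the future C3; no stereocenter is formed.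

Step 3
Reactants: 4 3-methoxy-2-[1-(trimethylsilyloxy)ethenyl]cyclohex-2-en-1-one; 5 octadecanal
Product: 8 (2S)-2-heptadecyl-2,3,7,8-tetrahydro-4H-chromene-4,5(6H)-dione, via silyl aldol adduct 6 (not isolated), via hydroxy ketone 7 (not isolated)
Conditions: (R)-BINOL (20 mol %), Ti(OiPr)4 (10 mol %), 4 Å MS, Et2O, −20 °C; then CF3CO2H (1.0 equiv), CH2Cl2, 0 °C; aq. NaHCO3
Reagents that add atoms: none
Why: The BINOL–Ti(OiPr)4 Lewis acid activates aldehyde 5, and the terminal CH2 of silyl enol ether 4 (the future C3) adds to its Re face through an open transition state (Mukaiyama aldol), which forms C2–C3 and, after silyl transfer, adduct 6; acid then frees the C2 hydroxyl (7), which adds to C8a of the β-methoxy enone and expels methanol, which forms O1–C8a. The closest known reaction type is the BINOL–titanium-catalysed aldol/cyclocondensation (formal oxa-Diels–Alder reaction) of 1-alkoxy-3-silyloxy-1,3-dienes with aliphatic aldehydes to give 2-alkyl-2,3-dihydro-4H-pyran-4-ones. Ring B closes by a 6-endo-trig conjugate addition–elimination (vinylogous transesterification), which restores the C4a=C8a enol ether. The only new stereocenter, C2, is set by the catalyst through ligand-controlled choice of the aldehyde face, since the diene is achiral. The step needs C–C bonding at C3 and O-closure at C8a: C3 is the only nucleophilic terminus of 4, and C8a is the only electrophilic carbon that the C2 oxygen can reach through a six-membered transition state, the loss of methanol making the closure irreversible. Self-aldolisation of 5 is avoided because no base is present and the aldehyde reacts only when bound to the Lewis acid.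

Step 4
Reactants: 8 (2S)-2-heptadecyl-2,3,7,8-tetrahydro-4H-chromene-4,5(6H)-dione
Product: 9 (2S,4R)-2-heptadecyl-4-hydroxy-2,3,4,6,7,8-hexahydro-5H-chromen-5-one
Conditions: NaBH4 (0.5 equiv), CeCl3·7H2O (1.0 equiv), MeOH/CH2Cl2 (3:1), −78 °C; pH 7 phosphate buffer
Reagents that add atoms: none
Why: Luche 1,2-reduction: C4 is the carbonyl of a 2,3-dihydro-4H-pyran-4-one and is made more electrophilic than the carbocyclic C5 carbonyl by the inductive pull of O1 through C2–C3, so the first hydride should go to C4 at −78 °C, and the product, now a plain vinylogous ester hydrogen-bonded to the new hydroxyl, should resist further reduction; hydride adds axially to the half-chair of ring B on the face of the axial C2–H, which places the hydroxyl pseudo-equatorial and cis to the C2 chain and so sets C4 as R under control of C2.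

## Compound list

1 | 2-acetylcyclohexane-1,3-dione (drawn as its ring enol) | CC(=O)C1=C(O)CCCC1=O | starting material
2 | 2-acetyl-3-methoxycyclohex-2-en-1-one | COC1=C(C(C)=O)C(=O)CCC1 | intermediate
3 | lithium 1-(2-methoxy-6-oxocyclohex-1-en-1-yl)ethen-1-olate (lithium enolate of 2) | [Li+].[O-]C(=C)C1=C(OC)CCCC1=O | intermediate
4 | 3-methoxy-2-[1-(trimethylsilyloxy)ethenyl]cyclohex-2-en-1-one | COC1=C(C(=C)O[Si](C)(C)C)C(=O)CCC1 | intermediate
5 | octadecanal | CCCCCCCCCCCCCCCCCC=O | starting material
6 | 3-methoxy-2-[(3S)-3-(trimethylsilyloxy)icosanoyl]cyclohex-2-en-1-one | CCCCCCCCCCCCCCCCC[C@@H](CC(=O)C1=C(OC)CCCC1=O)O[Si](C)(C)C | intermediate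
7 | 2-[(3S)-3-hydroxyicosanoyl]-3-methoxycyclohex-2-en-1-one | CCCCCCCCCCCCCCCCC[C@H](O)CC(=O)C1=C(OC)CCCC1=O | intermediate
8 | (2S)-2-heptadecyl-2,3,7,8-tetrahydro-4H-chromene-4,5(6H)-dione | CCCCCCCCCCCCCCCCC[C@H]1CC(=O)C2=C(CCCC2=O)O1 | intermediate
9 | (2S,4R)-2-heptadecyl-4-hydroxy-2,3,4,6,7,8-hexahydro-5H-chromen-5-one | CCCCCCCCCCCCCCCCC[C@H]1C[C@@H](O)C2=C(CCCC2=O)O1 | target

## Step count and risks

Total step count: 4. Longest linear sequence: 4 steps (1 to 2 to 4 to 8 to 9); octadecanal 5 enters in step 3.

The three steps most likely to fail:

1. Step 4, misdirected hydride delivery. Both carbonyls of 8 are vinylogous-ester carbonyls on the same enol ether, so hydride may also be delivered to C5. In addition, exposure of 8 to base can open ring B by a retro-oxa-Michael reaction and erode C2, so 8 should be reduced directly after isolation. The fallback sets out from 4 (with 5) and comes back at 9; it reduces before ring B is closed. The BINOL–Ti(OiPr)4 aldol of step 3 would be stopped before the acid stage (pH 7 work-up; the silyl ether of 6 cleaved with pyridine-buffered HF·pyridine in THF at 0 °C) and hydroxy ketone 7 isolated. Evans–Saksena reduction (Me4NBH(OAc)3, MeCN/AcOH, −30 °C) delivers hydride from boron bound to the C2 hydroxyl, which can reach only the β-carbonyl C4, and should give the 1,3-anti diol 2-[(1R,3S)-1,3-dihydroxyicosyl]-3-methoxycyclohex-2-en-1-one F1. The 1,3-anti diol corresponds to the 2,4-cis ring. Ring B would then be closed at the alcohol oxidation level by intramolecular addition–elimination of the C2 hydroxyl at C8a (K2CO3, MeOH, 0 °C to rt), which gives 9.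

2. Step 3, insufficient facial discrimination or stalled catalyst turnover. Diene 4 is less nucleophilic than simple 1-alkoxy-3-silyloxy dienes, and its ring carbonyl can bind titanium. The fallback sets out from 2 and comes back at 8; it makes C2–C3 by acylation and sets C2 by asymmetric hydrogenation. Ketone 2 would be deprotonated with LiN(SiMe3)2 (2.2 equiv, THF, −78 °C) to enolate 3 and acylated with octadecanoyl chloride to give the β-diketone 3-methoxy-2-(3-oxoicosanoyl)cyclohex-2-en-1-one F2. Noyori hydrogenation ([RuCl2((S)-BINAP)], H2, MeOH) should reduce only the alkyl-flanked ketone, because the other carbonyl is conjugated to and shielded by the tetrasubstituted alkene, and give 7. Treatment of 7 with CF3CO2H as in the second stage of step 3 closes ring B to 8.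

3. Step 1, alkylation at the wrong oxygen. Methylation at the acetyl oxygen would give the exocyclic enol ether and misplace the leaving group. The fallback sets out from 1 and comes back at 2; it replaces direct alkylation by activation and substitution. Oxalyl chloride (DMF cat., CH2Cl2, 0 °C) should convert the ring enol into the vinylogous acid chloride 2-acetyl-3-chlorocyclohex-2-en-1-one F3, and NaOMe in MeOH at 0 °C should give 2 by addition–elimination at the ring carbon.

## Further compounds

F1 | step 4 | 2-[(1R,3S)-1,3-dihydroxyicosyl]-3-methoxycyclohex-2-en-1-one | CCCCCCCCCCCCCCCCC[C@H](O)C[C@@H](O)C1=C(OC)CCCC1=O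
F2 | step 3 | 3-methoxy-2-(3-oxoicosanoyl)cyclohex-2-en-1-one | CCCCCCCCCCCCCCCCCC(=O)CC(=O)C1=C(OC)CCCC1=O
F3 | step 1 | 2-acetyl-3-chlorocyclohex-2-en-1-one | CC(=O)C1=C(Cl)CCCC1=O
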